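**Strategy.** Everything rests on cutting the conjugated triene at C9'–C10' and, in the same retrosynthetic move, removing the methyl group from C8' (chain numbered C1' at lactone ring A to C11' at butenolide ring B). The feature used is the E-trisubstituted C8'(CH3)=C9' alkene bonded directly to the E-C10'=C11' vinyl arm of ring B. In one flask CH3 and aluminium are added cis across a terminal alkyne and the resulting alkenyl metal is coupled with an E-iodovinyl butenolide, giving two C–C bonds and two defined alkenes. The alkyne partner is a C9 dienyne whose terminal vinyl group is kept for a closing hydroboration–Suzuki union with the chiral-pool Z-enol triflate of ring A.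

Key step: step 6

Remark: in the target, the exocyclic C3=C1' alkene of ring A is read as Z (C2' lies on the side of the lactone carbonyl) and C5 of ring A as R. The route is planned for exactly these descriptors.

**Fragment 1: dienyne**

Step 1
Reactants: 1 pent-4-yn-1-ol
Product: 2 pent-4-ynal
Conditions: TEMPO (10 mol %), PhI(OAc)2, CH2Cl2, rt
Reagents that add atoms: none
Why: The oxoammonium-mediated (TEMPO) alcohol oxidation stops at the aldehyde under anhydrous, near-neutral conditions and leaves the terminal alkyne alone; the volatile aldehyde is carried on as a concentrated solution.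

Step 2
Reactants: 2 pent-4-ynal
Product: 3 (E)-2-methylhept-2-en-6-ynal
Conditions: Ph3P=C(CH3)CHO, toluene, 80 °C
Reagents that add atoms: 2-(triphenylphosphoranylidene)propanal, CC(C=O)=P(c1ccccc1)(c1ccccc1)c1ccccc1
Why: Wittig olefination with a formyl-stabilised ylide should give the E-trisubstituted enal, and the α-branched product is much less reactive towards a second olefination than the unhindered aldehyde 2.

Step 3
Reactants: 3 (E)-2-methylhept-2-en-6-ynal
Product: 4 (E)-6-methylocta-5,7-dien-1-yne
Conditions: Ph3PCH3Br (1.2 equiv), n-BuLi (1.1 equiv), THF, 0 °C; then 3, −78 °C to rt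
Reagents that add atoms: methyltriphenylphosphonium bromide, C[P+](c1ccccc1)(c1ccccc1)c1ccccc1.[Br-]
Why: Wittig methylenation attacks only the carbonyl carbon, so the E alkene is untouched, and the ylide (kept free of surplus n-BuLi) is not basic enough to consume the alkyne C–H.

**Fragment 2: iodovinyl butenolide**

Step 4
Reactants: 5 4-bromofuran-2(5H)-one; 6 (E)-1,2-bis(tributylstannyl)ethene (2 equiv)
Product: 7 (E)-4-[2-(tributylstannyl)vinyl]furan-2(5H)-one
Conditions: Pd2(dba)3 (2.5 mol %), AsPh3 (10 mol %), THF, 50 °C
Reagents that add atoms: none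
Why: In this Stille coupling, zerovalent palladium inserts into the activated C4–Br bond and one alkenyl–tin bond of excess 6 transfers with retention, while product 7, conjugated to the electron-poor ring, is a poorer nucleophile than 6, which holds back double coupling.

Step 5
Reactants: 7 (E)-4-[2-(tributylstannyl)vinyl]furan-2(5H)-one
Product: 8 (E)-4-(2-iodovinyl)furan-2(5H)-one
Conditions: I2, CH2Cl2, 0 °C, dark
Reagents that add atoms: iodine, [I][I]
Why: Iododestannylation is an ipso electrophilic substitution at the tin-bearing carbon with retention of the E geometry, and the electron-poor butenolide alkene does not add iodine.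

**Key union**

Step 6
Reactants: 4 (E)-6-methylocta-5,7-dien-1-yne; 9 trimethylaluminium; 8 (E)-4-(2-iodovinyl)furan-2(5H)-one
Product: 12 4-[(1E,3E,7E)-4,8-dimethyldeca-1,3,7,9-tetraen-1-yl]furan-2(5H)-one, via alkenyldimethylalane 10 (not isolated), via alkenylzinc chloride 11 (not isolated)
Conditions: 9 (2 equiv), Cp2ZrCl2 (25 mol %), ClCH2CH2Cl, 0 °C to rt; volatiles removed in vacuo; THF, ZnCl2 (1 equiv), 8, Pd(PPh3)4 (5 mol %), rt
Reagents that add atoms: trimethylaluminium (9), C[Al](C)C
Why: AlMe3 methylates Cp2ZrCl2 to an aluminium-activated Zr–CH3 complex, the alkyne inserts into that bond through a four-centre transition state so that the new methyl sits on the substituted carbon C8' and the metal on the CH terminus C9', cis to each other, and Zr/Al exchange releases alane 10 and returns the zirconocene. Once surplus AlMe3 has been stripped off under vacuum, ZnCl2 converts 10 into the more readily transmetalating 11, zerovalent palladium inserts into the C–I bond of 8, and transmetalation followed by reductive elimination forges C9'–C10' without disturbing either alkene. The closest known reaction types are zirconium-catalysed carboalumination of 1-alkynes and the zinc-assisted Negishi alkenyl–alkenyl coupling, here run back to back. No ring is closed and no stereocentre is made; what is set is the E geometry at C8'=C9' (cis addition with the metal at the terminus, steered by the steric difference between the CH end and the carbon bearing C7'), while the E geometry at C10'=C11' is inherited from 8. The alkyne must react ahead of the 1,3-diene and the trisubstituted alkene of 4, which the unhindered and far more reactive triple bond secures at or below room temperature. The butenolide must survive, which is secured by placing it in the electrophile so that it meets only mild alkenyl-aluminium and alkenyl-zinc species and never free AlMe3.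

**Fragment 3: ring A**

Step 7
Reactants: 13 (R)-5-oxotetrahydrofuran-2-carboxylic acid
Product: 14 (R)-5-(hydroxymethyl)dihydrofuran-2(3H)-one
Conditions: BH3·SMe2, THF, 0 °C to rt; MeOH quench, evaporation
Reagents that add atoms: none
Why: Chemoselective borane reduction takes the free carboxylic acid far faster than the lactone and does not touch the stereocentre.

Step 8
Reactants: 14 (R)-5-(hydroxymethyl)dihydrofuran-2(3H)-one
Product: 15 (R)-5-oxotetrahydrofuran-2-carbaldehyde
Conditions: (COCl)2, DMSO, CH2Cl2, −78 °C; Et3N, −78 to −30 °C; Et2O, filtration, no aqueous work-up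
Reagents that add atoms: none
Why: Swern oxidation at low temperature gives the water-soluble, epimerisable α-acyloxy aldehyde without over-oxidation, and it is used at once.

Step 9
Reactants: 15 (R)-5-oxotetrahydrofuran-2-carbaldehyde
Product: 16 (R)-5-(2-methylprop-1-en-1-yl)dihydrofuran-2(3H)-one
Conditions: i-PrPPh3I (1.2 equiv), n-BuLi (1.1 equiv), THF, 0 °C; then 15, −78 to 0 °C
Reagents that add atoms: isopropyltriphenylphosphonium iodide, CC(C)[P+](c1ccccc1)(c1ccccc1)c1ccccc1.[I-]
Why: In this Wittig olefination with a non-stabilised ylide, addition to the aldehyde at −78 °C should outrun enolisation and lactone attack, no alkene geometry arises (two methyl groups), and the C5 configuration is carried over as R.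

Step 10
Reactants: 16 (R)-5-(2-methylprop-1-en-1-yl)dihydrofuran-2(3H)-one
Product: 18 (5R)-3-(hydroxymethylidene)-5-(2-methylprop-1-en-1-yl)dihydrofuran-2(3H)-one, via sodium enolate 17 (not isolated)
Conditions: NaH, HCO2Et, EtOH (cat.), Et2O, 0 °C to rt; cold 1 M HCl
Reagents that add atoms: ethyl formate, CCOC=O
Why: The crossed Claisen condensation at the only enolisable position (C3) is driven by formation of the stabilised salt 17, and the C5–H is not acidic, so the stereocentre is safe.

Step 11
Reactants: 18 (5R)-3-(hydroxymethylidene)-5-(2-methylprop-1-en-1-yl)dihydrofuran-2(3H)-one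
Product: 20 (Z)-[(5R)-5-(2-methylprop-1-en-1-yl)-2-oxodihydrofuran-3(2H)-ylidene]methyl trifluoromethanesulfonate, via lithium chelate 19 (not isolated)
Conditions: LiOTf (2 equiv), Et3N, CH2Cl2, 0 °C; Tf2O, −78 to 0 °C
Reagents that add atoms: trifluoromethanesulfonic anhydride, O=S(=O)(OS(=O)(=O)C(F)(F)F)C(F)(F)F
Why: In this chelation-controlled O-sulfonylation of a 1,3-dicarbonyl enolate, Li+ bridges the enolate oxygen and the lactone carbonyl oxygen, so the oxygen that is triflated sits cis to C2=O and the Z-enol triflate should predominate, with any E isomer removable by chromatography.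

**Closing union**

Step 12
Reactants: 12 4-[(1E,3E,7E)-4,8-dimethyldeca-1,3,7,9-tetraen-1-yl]furan-2(5H)-one; 20 Z-enol triflate of ring A
Product: 22 CNP0187251.2 (3Z,5R)-3-[(4E,8E,10E)-4,8-dimethyl-11-(5-oxo-2,5-dihydrofuran-3-yl)undeca-4,8,10-trien-1-ylidene]-5-(2-methylprop-1-en-1-yl)dihydrofuran-2(3H)-one, via B-alkyl-9-BBN adduct 21 (not isolated)
Conditions: 9-BBN (1.1 equiv), THF, 0 °C to rt; then 20, PdCl2(dppf) (5 mol %), AsPh3 (10 mol %), 3 M aq. K3PO4, DMF, rt
Reagents that add atoms: none
Why: 9-BBN adds anti-Markovnikov to the only monosubstituted alkene (boron at C2'), and the B-alkyl Suzuki–Miyaura coupling then replaces OTf at C1' with retention, so that C2' ends up cis to the lactone carbonyl (Z); ring A never meets the borane, and the mild phosphate base at rt spares both lactones and C5.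

**Compound list**

1 | pent-4-yn-1-ol | C#CCCCO | starting material
2 | pent-4-ynal | C#CCCC=O | intermediate
3 | (E)-2-methylhept-2-en-6-ynal | O=C/C(C)=C/CCC#C | intermediate
4 | (E)-6-methylocta-5,7-dien-1-yne | C=C/C(C)=C/CCC#C | intermediate
5 | 4-bromofuran-2(5H)-one | O=C1C=C(Br)CO1 | starting material
6 | (E)-1,2-bis(tributylstannyl)ethene | CCCC[Sn](CCCC)(CCCC)/C=C/[Sn](CCCC)(CCCC)CCCC | starting material
7 | (E)-4-[2-(tributylstannyl)vinyl]furan-2(5H)-one | CCCC[Sn](CCCC)(CCCC)/C=C/C1=CC(=O)OC1 | intermediate
8 | (E)-4-(2-iodovinyl)furan-2(5H)-one | I/C=C/C1=CC(=O)OC1 | intermediate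
9 | trimethylaluminium | C[Al](C)C | starting material
10 | dimethyl[(1E,5E)-2,6-dimethylocta-1,5,7-trien-1-yl]alane | C=C/C(C)=C/CC/C(C)=C/[Al](C)C | intermediate
11 | [(1E,5E)-2,6-dimethylocta-1,5,7-trien-1-yl]zinc chloride | C=C/C(C)=C/CC/C(C)=C/[Zn]Cl | intermediate
12 | 4-[(1E,3E,7E)-4,8-dimethyldeca-1,3,7,9-tetraen-1-yl]furan-2(5H)-one | C=C/C(C)=C/CC/C(C)=C/C=C/C1=CC(=O)OC1 | intermediate
13 | (R)-5-oxotetrahydrofuran-2-carboxylic acid | OC(=O)[C@H]1CCC(=O)O1 | starting material
14 | (R)-5-(hydroxymethyl)dihydrofuran-2(3H)-one | OC[C@H]1CCC(=O)O1 | intermediate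
15 | (R)-5-oxotetrahydrofuran-2-carbaldehyde | O=C[C@H]1CCC(=O)O1 | intermediate
16 | (R)-5-(2-methylprop-1-en-1-yl)dihydrofuran-2(3H)-one | CC(C)=C[C@H]1CCC(=O)O1 | intermediate
17 | sodium enolate of the 3-formyl lactone (geometry not fixed) | CC(C)=C[C@H]1CC(=C[O-])C(=O)O1.[Na+] | intermediate
18 | (5R)-3-(hydroxymethylidene)-5-(2-methylprop-1-en-1-yl)dihydrofuran-2(3H)-one (enol tautomer of the 3-formyl lactone, geometry not fixed) | CC(C)=C[C@H]1CC(=CO)C(=O)O1 | intermediate
19 | lithium chelate of the Z-enolate of 18 | CC(C)=C[C@H]1C/C(=C/[O-])C(=O)O1.[Li+] | intermediate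
20 | (Z)-[(5R)-5-(2-methylprop-1-en-1-yl)-2-oxodihydrofuran-3(2H)-ylidene]methyl trifluoromethanesulfonate | CC(C)=C[C@H]1C/C(=C/OS(=O)(=O)C(F)(F)F)C(=O)O1 | intermediate
21 | 4-[(1E,3E,7E)-10-(9-borabicyclo[3.3.1]nonan-9-yl)-4,8-dimethyldeca-1,3,7-trien-1-yl]furan-2(5H)-one | B1(CC/C(C)=C/CC/C(C)=C/C=C/C2=CC(=O)OC2)C3CCCC1CCC3 | intermediate
22 | CNP0187251.2, (3Z,5R)-3-[(4E,8E,10E)-4,8-dimethyl-11-(5-oxo-2,5-dihydrofuran-3-yl)undeca-4,8,10-trien-1-ylidene]-5-(2-methylprop-1-en-1-yl)dihydrofuran-2(3H)-one | CC(C)=C[C@H]1C/C(=C/CC/C(C)=C/CC/C(C)=C/C=C/C2=CC(=O)OC2)C(=O)O1 | target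

**Step count.** Total: 12 steps. Longest linear sequence: 6 steps (13 to 22, steps 7 to 12).

**Steps most likely to fail**

Step 6.
- What may go wrong: carbometalation may be incomplete or insufficiently regioselective, residual methylaluminium species may attack the butenolide, and slow transmetalation may let homocoupling compete.
- Fallback, from 4 (through 10) and 7, back at 12: the one-pot process is split and the polarity of the coupling is reversed.
- Alane 10 is made as before and quenched with I2 in THF at −30 °C. This gives (3E,7E)-8-iodo-3,7-dimethylocta-1,3,7-triene F1, which can be purified from any regioisomer.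
- F1 is then joined to stannane 7, already in hand from step 4, by Stille coupling (Pd2(dba)3, AsPh3, NMP, rt) to give 12.
- The butenolide then never meets aluminium, and step 5 is no longer needed.

Step 12.
- What may go wrong: hydroboration may spread beyond the terminal vinyl group, or the aqueous base may hydrolyse the enol triflate or deprotonate the butenolide before transmetalation takes place.
- Fallback, from 12, back at 22: boron is exchanged for zinc so that the C1'–C2' bond is made without any base.
- 12 is hydroborated as before and 21 is oxidised with NaBO3·4H2O in THF/H2O. This gives 4-[(1E,3E,7E)-10-hydroxy-4,8-dimethyldeca-1,3,7-trien-1-yl]furan-2(5H)-one F2, which can be freed from over-hydroborated material.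
- An Appel-type iodination (I2, PPh3, imidazole, CH2Cl2, 0 °C) gives 4-[(1E,3E,7E)-10-iodo-4,8-dimethyldeca-1,3,7-trien-1-yl]furan-2(5H)-one F3.
- LiCl-promoted insertion of Zn dust in THF gives the corresponding alkylzinc iodide F4.
- Negishi coupling of F4 with 20 (PdCl2(dppf), THF, rt) gives 22 with retention at C1'.

Step 11.
- What may go wrong: the enolate may escape lithium chelation, because the exocyclic five-ring geometry widens the O–O bite, so geometric control in the O-sulfonylation is lost. The triflate may also hydrolyse during purification.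
- Fallback, from 18 (and from 12 through F2 to F4), back at 22: the triflate is replaced by a hydrolytically robust sulfonate, and the closing coupling is changed from boron to zinc.
- 18 is treated with TsCl, N-methylimidazole and LiOH in CH2Cl2 at 0 °C, where the N-tosylimidazolium salt transfers the sulfonyl group to the lithium enolate. This gives (Z)-[(5R)-5-(2-methylprop-1-en-1-yl)-2-oxodihydrofuran-3(2H)-ylidene]methyl 4-methylbenzenesulfonate F5.
- F5 is expected to tolerate chromatography and crystallisation for removal of the E isomer, and the unwanted isomer can be hydrolysed back to 18.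
- F5 is then coupled base-free with the alkylzinc iodide F4 (PdCl2(dppf), THF, 40 °C) to give 22.

**Further compounds**

F1 | step 6 | (3E,7E)-8-iodo-3,7-dimethylocta-1,3,7-triene | C=C/C(C)=C/CC/C(C)=C/I
F2 | step 12 | 4-[(1E,3E,7E)-10-hydroxy-4,8-dimethyldeca-1,3,7-trien-1-yl]furan-2(5H)-one | OCC/C(C)=C/CC/C(C)=C/C=C/C1=CC(=O)OC1
F3 | step 12 | 4-[(1E,3E,7E)-10-iodo-4,8-dimethyldeca-1,3,7-trien-1-yl]furan-2(5H)-one | ICC/C(C)=C/CC/C(C)=C/C=C/C1=CC(=O)OC1
F4 | step 12 | [(3E,7E,9E)-3,7-dimethyl-10-(5-oxo-2,5-dihydrofuran-3-yl)deca-3,7,9-trien-1-yl]zinc iodide | I[Zn]CC/C(C)=C/CC/C(C)=C/C=C/C1=CC(=O)OC1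
F5 | step 11 | (Z)-[(5R)-5-(2-methylprop-1-en-1-yl)-2-oxodihydrofuran-3(2H)-ylidene]methyl 4-methylbenzenesulfonate | CC(C)=C[C@H]1C/C(=C/OS(=O)(=O)c2ccc(C)cc2)C(=O)O1
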